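**Retrosynthetic overview** (abietane numbering throughout)

- The strategy rests on the C20 lactone that bridges C10 and C7 across ring B (a 2-oxabicyclo[2.2.2]octanone on the arene bond C8–C9). The atoms C10, C20, O, C7, C6 and C5 form a six-atom array in which C7–O can be the breaking bond of a [3,3] shift.
- Target ⇒ debenzylation, silyl/acetate exchange and hydrogenation ⇒ ring A by ring-closing metathesis across C2=C3 ⇒ bridged lactone by acid closure of the C20 acid onto the C6=C7 styrene.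
- Key disconnection C5–C10 (ring B): Ireland–Claisen ring contraction of a (7S)-1-alkenyl-4-allyl-isochroman-3-one, in which C7 relays its configuration to C10 and C5.
- Isochromanone ⇒ aryl aldehyde + (E)-alkenylzinc (sets C7). The arene comes from 3-bromo-4,5-dihydroxybenzaldehyde: C10/C20 by iodination and Negishi coupling at C9, the C15 side chain by Suzuki coupling and asymmetric hydroboration at C13.
- Ring order: lactone ring of the isochromanone → ring B (key step) → bridged lactone → ring A.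

Key step: step 14

Assumption: the facial sense quoted for the two ligand-controlled steps (7 and 12) follows the usual models; if either ligand gave the opposite face, its enantiomer would be used and nothing else changes.

Step 1
Reactants: 1 3-bromo-4,5-dihydroxybenzaldehyde
Product: 2 4-(benzyloxy)-3-bromo-5-hydroxybenzaldehyde
Conditions: BnBr (1.05 equiv), NaHCO3, NaI (cat.), DMF, 40 °C
Reagents that add atoms: benzyl bromide, BrCc1ccccc1
Why: Williamson etherification in which the 4-OH (para to the formyl group, ortho to bromine) is the more acidic phenol, so weak base forms only its phenoxide and only the C12 oxygen should be benzylated.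

Step 2
Reactants: 2 4-(benzyloxy)-3-bromo-5-hydroxybenzaldehyde
Product: 3 4-(benzyloxy)-5-bromo-3-hydroxy-2-iodobenzaldehyde
Conditions: ICl (1.1 equiv), pyridine, 1,4-dioxane, 0 °C → rt
Reagents that add atoms: iodine monochloride, ClI
Why: Electrophilic aromatic iodination directed by the free C11 hydroxyl to its ortho position C9 (between OH and CHO), the para position C14 being buried between CHO and Br.

Step 3
Reactants: 3 4-(benzyloxy)-5-bromo-3-hydroxy-2-iodobenzaldehyde
Product: 4 3,4-bis(benzyloxy)-5-bromo-2-iodobenzaldehyde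
Conditions: BnBr, K2CO3, DMF, 60 °C
Reagents that add atoms: benzyl bromide, BrCc1ccccc1
Why: Williamson etherification of the remaining phenol; benzyl ethers are chosen for the catechol because they can be removed at the end without touching an acetate or the lactone.

Step 4
Reactants: 4 3,4-bis(benzyloxy)-5-bromo-2-iodobenzaldehyde
Product: 5 1,2-bis(benzyloxy)-3-bromo-5-(dimethoxymethyl)-6-iodobenzene
Conditions: HC(OMe)3, TsOH·H2O (cat.), MeOH, rt; Et3N quench
Reagents that add atoms: trimethyl orthoformate, COC(OC)OC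
Why: Acid-catalysed acetalisation that masks the aldehyde against the zinc enolate, the copper hydride and the amide base of the next steps.

Step 5
Reactants: 5 1,2-bis(benzyloxy)-3-bromo-5-(dimethoxymethyl)-6-iodobenzene; 6 (2-ethoxy-2-oxoethyl)zinc bromide
Product: 7 ethyl 2-[2,3-bis(benzyloxy)-4-bromo-6-(dimethoxymethyl)phenyl]acetate
Conditions: 6 (1.3 equiv), Pd2(dba)3 (2.5 mol %), XPhos (10 mol %), THF, 50 °C
Reagents that add atoms: none
Why: Negishi-type palladium-catalysed arylation of a Reformatsky reagent, in which oxidative addition into C–I is much faster than into C–Br and the bulky biarylphosphine allows coupling at the di-ortho-substituted C9, installing C10 and C20.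

Step 6
Reactants: 7 ethyl 2-[2,3-bis(benzyloxy)-4-bromo-6-(dimethoxymethyl)phenyl]acetate; 8 isopropenylboronic acid pinacol ester
Product: 9 ethyl 2-[2,3-bis(benzyloxy)-6-(dimethoxymethyl)-4-(prop-1-en-2-yl)phenyl]acetate
Conditions: 8 (1.5 equiv), Pd(OAc)2 (3 mol %), SPhos (6 mol %), K3PO4, toluene/H2O, 80 °C
Reagents that add atoms: none
Why: Suzuki–Miyaura coupling of the remaining aryl bromide at C13, with ester and acetal stable to aqueous phosphate.

Step 7
Reactants: 9 ethyl 2-[2,3-bis(benzyloxy)-6-(dimethoxymethyl)-4-(prop-1-en-2-yl)phenyl]acetate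
Product: 11 ethyl 2-{2,3-bis(benzyloxy)-6-(dimethoxymethyl)-4-[(2S)-1-hydroxypropan-2-yl]phenyl}acetate, via alkyl pinacol boronate 10 (not isolated)
Conditions: CuCl (5 mol %), (R)-DTBM-SEGPHOS (6 mol %), NaOt-Bu (10 mol %), HBpin (1.5 equiv), toluene, rt; then NaBO3·4H2O, THF/H2O, rt
Reagents that add atoms: sodium perborate, [Na+].[Na+].O[B-]1(O)OO[B-](O)(O)OO1
Why: Copper hydride-catalysed enantioselective anti-Markovnikov hydroboration of the 1,1-disubstituted aryl alkene followed by stereoretentive C–B oxidation, the chiral bisphosphine–CuH adding to one enantioface and so setting C15 as (S) by catalyst control.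

Step 8
Reactants: 11 ethyl 2-{2,3-bis(benzyloxy)-6-(dimethoxymethyl)-4-[(2S)-1-hydroxypropan-2-yl]phenyl}acetate
Product: 12 ethyl 2-{2,3-bis(benzyloxy)-4-[(2S)-1-(tert-butyldiphenylsilyloxy)propan-2-yl]-6-(dimethoxymethyl)phenyl}acetate
Conditions: TBDPSCl, imidazole, DMF, rt
Reagents that add atoms: tert-butyl(chloro)diphenylsilane, CC(C)(C)[Si](Cl)(c1ccccc1)c1ccccc1
Why: Silylation of the primary alcohol with a group that should survive the amide bases and the later catalytic acid step.

Step 9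
Reactants: 12 ethyl 2-{2,3-bis(benzyloxy)-4-[(2S)-1-(tert-butyldiphenylsilyloxy)propan-2-yl]-6-(dimethoxymethyl)phenyl}acetate; 13 allyl bromide
Product: 15 ethyl 2-{2,3-bis(benzyloxy)-4-[(2S)-1-(tert-butyldiphenylsilyloxy)propan-2-yl]-6-formylphenyl}pent-4-enoate (C10 epimers), via allylated acetal 14 (not isolated)
Conditions: LDA (1.1 equiv), THF, −78 °C; 13, −78 → −20 °C; then 1 M HCl, THF, rt
Reagents that add atoms: water, O
Why: Ester enolate alkylation at C10 followed by acetal hydrolysis in the work-up; the C10 configuration is irrelevant because it is erased in step 14, and dilute acid should leave silyl and benzyl ethers intact.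

Step 10
Reactants: 16 2,2-dimethylbut-3-enoic acid
Product: 17 2,2-dimethylbut-3-en-1-ol
Conditions: LiAlH4, Et2O, 0 °C → rt
Reagents that add atoms: none
Why: Hydride reduction of the carboxylic acid to the primary alcohol, the isolated alkene being inert.

Step 11
Reactants: 17 2,2-dimethylbut-3-en-1-ol
Product: 19 3,3-dimethylpent-1-en-4-yne, via 2,2-dimethylbut-3-enal 18 (not isolated)
Conditions: Dess–Martin periodinane, CH2Cl2, 0 °C → rt; filtered solution then dimethyl (1-diazo-2-oxopropyl)phosphonate, K2CO3, MeOH, 0 °C → rt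
Reagents that add atoms: dimethyl (1-diazo-2-oxopropyl)phosphonate, COP(=O)(OC)C(=[N+]=[N-])C(C)=O
Why: Dess–Martin oxidation followed by Ohira–Bestmann (Seyferth–Gilbert) homologation of the non-enolisable aldehyde, which is volatile and is therefore carried on in solution.

Step 12
Reactants: 15 ethyl 2-{2,3-bis(benzyloxy)-4-[(2S)-1-(tert-butyldiphenylsilyloxy)propan-2-yl]-6-formylphenyl}pent-4-enoate (C10 epimers); 19 3,3-dimethylpent-1-en-4-yne
Product: 22 ethyl 2-{2,3-bis(benzyloxy)-4-[(2S)-1-(tert-butyldiphenylsilyloxy)propan-2-yl]-6-[(1S,2E)-1-hydroxy-4,4-dimethylhexa-2,5-dien-1-yl]phenyl}pent-4-enoate (C10 epimers), via alkenylborane 20 (not isolated), via alkenylzinc 21 (not isolated)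
Conditions: 19 (1.6 equiv), Cy2BH, toluene, 0 °C → rt; Me2Zn, −78 °C; (−)-MIB (5 mol %), 15, −20 → 0 °C; aq. work-up
Reagents that add atoms: none
Why: Hydroboration of the terminal alkyne (faster than the neopentyl-type vinyl group with the bulky dialkylborane), boron-to-zinc transmetalation and amino alcohol-catalysed alkenylzinc addition, in which syn-hydroboration fixes the E-alkene and the (−)-MIB–zinc catalyst delivers the alkenyl group to the Si face of the aldehyde, setting C7 as (S) by catalyst control in both C10 epimers.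

Step 13
Reactants: 22 ethyl 2-{2,3-bis(benzyloxy)-4-[(2S)-1-(tert-butyldiphenylsilyloxy)propan-2-yl]-6-[(1S,2E)-1-hydroxy-4,4-dimethylhexa-2,5-dien-1-yl]phenyl}pent-4-enoate (C10 epimers)
Product: 23 (1S)-5,6-bis(benzyloxy)-7-[(2S)-1-(tert-butyldiphenylsilyloxy)propan-2-yl]-1-[(1E)-3,3-dimethylpenta-1,4-dien-1-yl]-4-(prop-2-en-1-yl)isochroman-3-one (C4 = C10 epimers)
Conditions: NaH (0.2 equiv), THF, 0 °C
Reagents that add atoms: none
Why: Alkoxide-catalysed intramolecular transesterification to the six-membered benzo-fused lactone, run under basic conditions so that the benzylic, allylic C7–O bond is not ionised and C7 keeps its configuration.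

Step 14
Reactants: 23 (1S)-5,6-bis(benzyloxy)-7-[(2S)-1-(tert-butyldiphenylsilyloxy)propan-2-yl]-1-[(1E)-3,3-dimethylpenta-1,4-dien-1-yl]-4-(prop-2-en-1-yl)isochroman-3-one (C10 epimers)
Product: 26 (1R,2S)-1-allyl-7,8-bis(benzyloxy)-6-[(2S)-1-(tert-butyldiphenylsilyloxy)propan-2-yl]-2-(2-methylbut-3-en-2-yl)-1,2-dihydronaphthalene-1-carboxylic acid, via silyl ketene acetal 24 (not isolated), via trimethylsilyl ester 25 (not isolated)
Conditions: KHMDS (1.2 equiv), THF/toluene, −78 °C, 30 min; TMSCl, −78 °C → rt; then 1 M HCl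
Reagents that add atoms: none
Why: Deprotonation at C10 and O-silylation give the cyclic silyl ketene acetal 24 (C10=C20), whose [3,3] shift (Ireland–Claisen rearrangement) forms C5–C10 while the benzylic, allylic C7–O bond breaks and the C6=C7 styrene and the C20 silyl ester appear; the closest known reaction type is the Ireland–Claisen ring contraction of ω-alkenyl lactones (six-membered alkenyl lactones and dioxanones to cyclohexene and dihydropyran carboxylic acids). Ring B is closed as a six-membered carbocycle by the shift itself, a ring contraction of the δ-lactone through a six-centre transition state in which lactone ring and alkenyl arm form a bicyclo[2.2.2]-shaped boat; a chair is impossible because the arene bond C8–C9 ties C7 to C10. C10 is set by C7: the alkenyl arm lies on one face of the lactone ring and C5 can bond only to that face of the planar ketene acetal, so both C10 epimers of 23 converge on (10R). C5 is set by the E geometry of the C5=C6 bond: in the boat H5 points at the arene and C4 away from it, which places H5 anti to C20 (5S, the trans A/B relationship) and C4 gauche to the C10 allyl group for the later ring closure. The step needs the concerted shift to outrun heterolysis or electrocyclic opening of the C7–O bond (an o-quinodimethane would reclose without memory of C7); the para oxygen at C12 should lower the barrier of the shift so that it runs at or below room temperature, and the ketene acetal is made at −78 °C and never heated.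

Step 15
Reactants: 26 (1R,2S)-1-allyl-7,8-bis(benzyloxy)-6-[(2S)-1-(tert-butyldiphenylsilyloxy)propan-2-yl]-2-(2-methylbut-3-en-2-yl)-1,2-dihydronaphthalene-1-carboxylic acid
Product: 27 (1R,2S,4S)-1-allyl-7,8-bis(benzyloxy)-6-[(2S)-1-(tert-butyldiphenylsilyloxy)propan-2-yl]-4-hydroxy-2-(2-methylbut-3-en-2-yl)-1,2,3,4-tetrahydronaphthalene-1-carboxylic acid 1,4-lactone (the C20→C7 bridged lactone)
Conditions: TfOH (10 mol %), CH2Cl2, −20 → 0 °C
Reagents that add atoms: none
Why: Acid-catalysed intramolecular hydroacyloxylation (Markovnikov lactonisation) in which protonation of the electron-rich styrene at C6 gives the C7 benzylic cation stabilised by the para C12 oxygen, and the C20 acid on C10 can reach C7 only from its own face, so the 2-oxabicyclo[2.2.2] lactone forms with C7 (S) dictated by C10.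

Step 16
Reactants: 27 the C20→C7 bridged lactone with C10 allyl and C5 2-methylbut-3-en-2-yl groups
Product: 28 11,12-di-O-benzyl-16-O-(tert-butyldiphenylsilyl)-2,3-didehydro-16-hydroxycarnosol (5S,7S,10R,15S)
Conditions: Grubbs II (5 mol %), CH2Cl2, 40 °C
Reagents that add atoms: none
Why: Ring-closing metathesis of the C10 allyl and C4 vinyl groups, held gauche on the rigid bicyclic lactone, closes six-membered ring A at C2=C3 with loss of ethylene.

Step 17
Reactants: 28 11,12-di-O-benzyl-16-O-(tert-butyldiphenylsilyl)-2,3-didehydro-16-hydroxycarnosol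
Product: 29 11,12-di-O-benzyl-16-O-(tert-butyldiphenylsilyl)-16-hydroxycarnosol
Conditions: H2 (1 atm), [Ir(cod)(PCy3)(py)]PF6 (5 mol %), CH2Cl2, rt
Reagents that add atoms: none
Why: Homogeneous hydrogenation with a cationic iridium catalyst that reduces the hindered cis-disubstituted C2=C3 alkene without hydrogenolysis of the benzyl ethers or of the benzylic lactone C7–O bond, which a palladium surface could cleave.

Step 18
Reactants: 29 11,12-di-O-benzyl-16-O-(tert-butyldiphenylsilyl)-16-hydroxycarnosol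
Product: 30 11,12-di-O-benzyl-16-hydroxycarnosol
Conditions: TBAF, AcOH, THF, rt
Reagents that add atoms: none
Why: Fluoride-mediated cleavage of the silyl ether, buffered with acetic acid so that the lactone is not opened.

Step 19
Reactants: 30 11,12-di-O-benzyl-16-hydroxycarnosol
Product: 31 16-acetoxy-11,12-di-O-benzylcarnosol
Conditions: Ac2O, pyridine, DMAP (cat.), CH2Cl2, rt
Reagents that add atoms: acetic anhydride, CC(=O)OC(C)=O
Why: Acylation of the only free hydroxyl group, done while the catechol is still protected so that no phenol/alcohol selectivity is needed.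

Step 20
Reactants: 31 16-acetoxy-11,12-di-O-benzylcarnosol
Product: 32 16-acetoxycarnosol, (5S,7S,10R,15S)-16-acetoxy-11,12-dihydroxyabieta-8,11,13-trien-20,7-olide (CNP0105472.1)
Conditions: BCl3 (4 equiv), pentamethylbenzene (6 equiv), CH2Cl2, −78 °C; aq. work-up
Reagents that add atoms: none
Why: Lewis acid debenzylation with a non-basic cation scavenger, which should cleave the two aryl benzyl ethers at −78 °C while the acetate and the lactone stay intact.

**Compound list**

1 | 3-bromo-4,5-dihydroxybenzaldehyde | O=Cc1cc(O)c(O)c(Br)c1 | starting material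
2 | 4-(benzyloxy)-3-bromo-5-hydroxybenzaldehyde | O=Cc1cc(O)c(OCc2ccccc2)c(Br)c1 | intermediate
3 | 4-(benzyloxy)-5-bromo-3-hydroxy-2-iodobenzaldehyde | O=Cc1cc(Br)c(OCc2ccccc2)c(O)c1I | intermediate
4 | 3,4-bis(benzyloxy)-5-bromo-2-iodobenzaldehyde | O=Cc1cc(Br)c(OCc2ccccc2)c(OCc2ccccc2)c1I | intermediate
5 | 1,2-bis(benzyloxy)-3-bromo-5-(dimethoxymethyl)-6-iodobenzene | COC(OC)c1cc(Br)c(OCc2ccccc2)c(OCc2ccccc2)c1I | intermediate
6 | (2-ethoxy-2-oxoethyl)zinc bromide | CCOC(=O)C[Zn]Br | starting material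
7 | ethyl 2-[2,3-bis(benzyloxy)-4-bromo-6-(dimethoxymethyl)phenyl]acetate | CCOC(=O)Cc1c(OCc2ccccc2)c(OCc2ccccc2)c(Br)cc1C(OC)OC | intermediate
8 | isopropenylboronic acid pinacol ester | CC(=C)B1OC(C)(C)C(C)(C)O1 | starting material
9 | ethyl 2-[2,3-bis(benzyloxy)-6-(dimethoxymethyl)-4-(prop-1-en-2-yl)phenyl]acetate | CCOC(=O)Cc1c(OCc2ccccc2)c(OCc2ccccc2)c(C(C)=C)cc1C(OC)OC | intermediate
10 | ethyl 2-{2,3-bis(benzyloxy)-6-(dimethoxymethyl)-4-[(2R)-1-(4,4,5,5-tetramethyl-1,3,2-dioxaborolan-2-yl)propan-2-yl]phenyl}acetate | CCOC(=O)Cc1c(OCc2ccccc2)c(OCc2ccccc2)c([C@H](C)CB2OC(C)(C)C(C)(C)O2)cc1C(OC)OC | intermediate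
11 | ethyl 2-{2,3-bis(benzyloxy)-6-(dimethoxymethyl)-4-[(2S)-1-hydroxypropan-2-yl]phenyl}acetate | CCOC(=O)Cc1c(OCc2ccccc2)c(OCc2ccccc2)c([C@H](C)CO)cc1C(OC)OC | intermediate
12 | ethyl 2-{2,3-bis(benzyloxy)-4-[(2S)-1-(tert-butyldiphenylsilyloxy)propan-2-yl]-6-(dimethoxymethyl)phenyl}acetate | CCOC(=O)Cc1c(OCc2ccccc2)c(OCc2ccccc2)c([C@H](C)CO[Si](c2ccccc2)(c2ccccc2)C(C)(C)C)cc1C(OC)OC | intermediate
13 | allyl bromide | C=CCBr | starting material
14 | ethyl 2-{2,3-bis(benzyloxy)-4-[(2S)-1-(tert-butyldiphenylsilyloxy)propan-2-yl]-6-(dimethoxymethyl)phenyl}pent-4-enoate (C10 epimers) | CCOC(=O)C(CC=C)c1c(OCc2ccccc2)c(OCc2ccccc2)c([C@H](C)CO[Si](c2ccccc2)(c2ccccc2)C(C)(C)C)cc1C(OC)OC | intermediate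
15 | ethyl 2-{2,3-bis(benzyloxy)-4-[(2S)-1-(tert-butyldiphenylsilyloxy)propan-2-yl]-6-formylphenyl}pent-4-enoate (C10 epimers) | CCOC(=O)C(CC=C)c1c(OCc2ccccc2)c(OCc2ccccc2)c([C@H](C)CO[Si](c2ccccc2)(c2ccccc2)C(C)(C)C)cc1C=O | intermediate
16 | 2,2-dimethylbut-3-enoic acid | C=CC(C)(C)C(=O)O | starting material
17 | 2,2-dimethylbut-3-en-1-ol | C=CC(C)(C)CO | intermediate
18 | 2,2-dimethylbut-3-enal | C=CC(C)(C)C=O | intermediate
19 | 3,3-dimethylpent-1-en-4-yne | C=CC(C)(C)C#C | intermediate
20 | dicyclohexyl[(1E)-3,3-dimethylpenta-1,4-dien-1-yl]borane | C=CC(C)(C)/C=C/B(C1CCCCC1)C1CCCCC1 | intermediate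
21 | [(1E)-3,3-dimethylpenta-1,4-dien-1-yl](methyl)zinc | C=CC(C)(C)/C=C/[Zn]C | intermediate
22 | ethyl 2-{2,3-bis(benzyloxy)-4-[(2S)-1-(tert-butyldiphenylsilyloxy)propan-2-yl]-6-[(1S,2E)-1-hydroxy-4,4-dimethylhexa-2,5-dien-1-yl]phenyl}pent-4-enoate (C10 epimers) | CCOC(=O)C(CC=C)c1c(OCc2ccccc2)c(OCc2ccccc2)c([C@H](C)CO[Si](c2ccccc2)(c2ccccc2)C(C)(C)C)cc1[C@@H](O)/C=C/C(C)(C)C=C | intermediate
23 | (1S)-5,6-bis(benzyloxy)-7-[(2S)-1-(tert-butyldiphenylsilyloxy)propan-2-yl]-1-[(1E)-3,3-dimethylpenta-1,4-dien-1-yl]-4-(prop-2-en-1-yl)isochroman-3-one (C10 epimers) | CC(C)(C)[Si](c1ccccc1)(c1ccccc1)OC[C@@H](C)c1cc2c(c(OCc3ccccc3)c1OCc1ccccc1)C(CC=C)C(=O)O[C@H]2/C=C/C(C)(C)C=C | intermediate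
24 | (1S)-4-allyl-5,6-bis(benzyloxy)-7-[(2S)-1-(tert-butyldiphenylsilyloxy)propan-2-yl]-1-[(1E)-3,3-dimethylpenta-1,4-dien-1-yl]-3-(trimethylsilyloxy)-1H-isochromene | CC(C)(C)[Si](c1ccccc1)(c1ccccc1)OC[C@@H](C)c1cc2c(c(OCc3ccccc3)c1OCc1ccccc1)C(CC=C)=C(O[Si](C)(C)C)O[C@H]2/C=C/C(C)(C)C=C | intermediate
25 | trimethylsilyl ester of acid 26 | CC(C)(C)[Si](c1ccccc1)(c1ccccc1)OC[C@@H](C)c1cc2c(c(OCc3ccccc3)c1OCc1ccccc1)[C@](CC=C)(C(=O)O[Si](C)(C)C)[C@H](C(C)(C)C=C)C=C2 | intermediate
26 | (1R,2S)-1-allyl-7,8-bis(benzyloxy)-6-[(2S)-1-(tert-butyldiphenylsilyloxy)propan-2-yl]-2-(2-methylbut-3-en-2-yl)-1,2-dihydronaphthalene-1-carboxylic acid | CC(C)(C)[Si](c1ccccc1)(c1ccccc1)OC[C@@H](C)c1cc2c(c(OCc3ccccc3)c1OCc1ccccc1)[C@](CC=C)(C(=O)O)[C@H](C(C)(C)C=C)C=C2 | intermediate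
27 | (1R,2S,4S)-1-allyl-7,8-bis(benzyloxy)-6-[(2S)-1-(tert-butyldiphenylsilyloxy)propan-2-yl]-4-hydroxy-2-(2-methylbut-3-en-2-yl)-1,2,3,4-tetrahydronaphthalene-1-carboxylic acid 1,4-lactone | CC(C)(C)[Si](c1ccccc1)(c1ccccc1)OC[C@@H](C)c1cc2c(c(OCc3ccccc3)c1OCc1ccccc1)[C@@]1(CC=C)[C@H](C(C)(C)C=C)C[C@@H]2OC1=O | intermediate
28 | 11,12-di-O-benzyl-16-O-(tert-butyldiphenylsilyl)-2,3-didehydro-16-hydroxycarnosol | CC(C)(C)[Si](c1ccccc1)(c1ccccc1)OC[C@@H](C)c1cc2c(c(OCc3ccccc3)c1OCc1ccccc1)[C@@]13CC=CC(C)(C)[C@@H]1C[C@@H]2OC3=O | intermediate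
29 | 11,12-di-O-benzyl-16-O-(tert-butyldiphenylsilyl)-16-hydroxycarnosol | CC(C)(C)[Si](c1ccccc1)(c1ccccc1)OC[C@@H](C)c1cc2c(c(OCc3ccccc3)c1OCc1ccccc1)[C@@]13CCCC(C)(C)[C@@H]1C[C@@H]2OC3=O | intermediate
30 | 11,12-di-O-benzyl-16-hydroxycarnosol | OC[C@@H](C)c1cc2c(c(OCc3ccccc3)c1OCc1ccccc1)[C@@]13CCCC(C)(C)[C@@H]1C[C@@H]2OC3=O | intermediate
31 | 16-acetoxy-11,12-di-O-benzylcarnosol | CC(=O)OC[C@@H](C)c1cc2c(c(OCc3ccccc3)c1OCc1ccccc1)[C@@]13CCCC(C)(C)[C@@H]1C[C@@H]2OC3=O | intermediate
32 | 16-acetoxycarnosol, (5S,7S,10R,15S)-16-acetoxy-11,12-dihydroxyabieta-8,11,13-trien-20,7-olide | CC(=O)OC[C@@H](C)c1cc2c(c(O)c1O)[C@@]13CCCC(C)(C)[C@@H]1C[C@@H]2OC3=O | target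

Total step count: 20. Longest linear sequence: 18 steps (1 → 32 through steps 1–9 and 12–20).

**Steps most likely to fail**

Step 14 (key step). Enolisation at the fully substituted C10, whose allyl group sits next to the C11 benzyloxy group, and the congested C5–C10 bond formation may be slow. Heterolysis or electrocyclic opening of the doubly activated C7–O bond could then compete and erode the chirality transfer. The fallback makes the quaternary centre by alkylation after a less hindered ring contraction; it sets out from 12 and comes back at 26. Acetal 12 is hydrolysed without prior allylation (1 M HCl, THF) to the non-allylated aldehyde F1. The alkenylzinc addition of step 12 (with 19, through 20 and 21) then gives the non-allylated hydroxy ester F2, and catalytic NaH closes the C10-unsubstituted lactone F3. Its ring contraction (LiHMDS, TMSCl, THF, −78 °C → rt; 1 M HCl) runs through the trisubstituted silyl ketene acetal F4 and the silyl ester F5 to the C10–H acid F6, in which C5 is set as in the main route. Double deprotonation (LDA, 2.2 equiv, THF, −78 → 0 °C) and allyl bromide 13 should alkylate the enediolate at C10 on the face anti to the bulky C5 substituent, which is the relative configuration of 26.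

Step 12. Hydroboration of the vinyl group of 19 beside the alkyne, or ligand-free background addition promoted by the boron by-product, would lower the yield and the facial selectivity at C7. The fallback sets C7 in an alkynylation and makes the E-alkene afterwards; it sets out from 15 and 19 and comes back at 22. Enyne 19 and Me2Zn give the alkynyl(methyl)zinc F7, which is added to 15 under dinuclear zinc–ProPhenol catalysis (ligand enantiomer chosen for the (S)-carbinol) to give the propargylic alcohol F8. Ruthenium-catalysed trans-hydrosilylation ([Cp*Ru(MeCN)3]PF6, (EtO)3SiH, CH2Cl2) gives the (Z)-vinylsilane F9 (either silicon regioisomer serves), and protodesilylation with AgF in THF/MeOH/H2O gives 22.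

Step 7. Enantioface discrimination may be poor for the ortho-benzyloxy-substituted 1,1-disubstituted alkene, which would leave C15 with low enantiomeric purity. The fallback sets C15 by asymmetric hydrogenation instead of hydroboration; it sets out from 9 and comes back at 11. Allylic oxidation (SeO2 cat., t-BuOOH, CH2Cl2, rt) gives the 2-arylallyl alcohol F10, and iridium–phosphinooxazoline-catalysed asymmetric hydrogenation of this 1,1-disubstituted allylic alcohol (H2, CH2Cl2) gives 11.

**Further compounds**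

F1 | step 14 | ethyl 2-{2,3-bis(benzyloxy)-4-[(2S)-1-(tert-butyldiphenylsilyloxy)propan-2-yl]-6-formylphenyl}acetate | CCOC(=O)Cc1c(OCc2ccccc2)c(OCc2ccccc2)c([C@H](C)CO[Si](c2ccccc2)(c2ccccc2)C(C)(C)C)cc1C=O
F2 | step 14 | ethyl 2-{2,3-bis(benzyloxy)-4-[(2S)-1-(tert-butyldiphenylsilyloxy)propan-2-yl]-6-[(1S,2E)-1-hydroxy-4,4-dimethylhexa-2,5-dien-1-yl]phenyl}acetate | CCOC(=O)Cc1c(OCc2ccccc2)c(OCc2ccccc2)c([C@H](C)CO[Si](c2ccccc2)(c2ccccc2)C(C)(C)C)cc1[C@@H](O)/C=C/C(C)(C)C=C
F3 | step 14 | (1S)-5,6-bis(benzyloxy)-7-[(2S)-1-(tert-butyldiphenylsilyloxy)propan-2-yl]-1-[(1E)-3,3-dimethylpenta-1,4-dien-1-yl]isochroman-3-one | CC(C)(C)[Si](c1ccccc1)(c1ccccc1)OC[C@@H](C)c1cc2c(c(OCc3ccccc3)c1OCc1ccccc1)CC(=O)O[C@H]2/C=C/C(C)(C)C=C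
F4 | step 14 | (1S)-5,6-bis(benzyloxy)-7-[(2S)-1-(tert-butyldiphenylsilyloxy)propan-2-yl]-1-[(1E)-3,3-dimethylpenta-1,4-dien-1-yl]-3-(trimethylsilyloxy)-1H-isochromene | CC(C)(C)[Si](c1ccccc1)(c1ccccc1)OC[C@@H](C)c1cc2c(c(OCc3ccccc3)c1OCc1ccccc1)C=C(O[Si](C)(C)C)O[C@H]2/C=C/C(C)(C)C=C
F5 | step 14 | trimethylsilyl (1R,2R)-7,8-bis(benzyloxy)-6-[(2S)-1-(tert-butyldiphenylsilyloxy)propan-2-yl]-2-(2-methylbut-3-en-2-yl)-1,2-dihydronaphthalene-1-carboxylate | CC(C)(C)[Si](c1ccccc1)(c1ccccc1)OC[C@@H](C)c1cc2c(c(OCc3ccccc3)c1OCc1ccccc1)[C@H](C(=O)O[Si](C)(C)C)[C@H](C(C)(C)C=C)C=C2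
F6 | step 14 | (1R,2R)-7,8-bis(benzyloxy)-6-[(2S)-1-(tert-butyldiphenylsilyloxy)propan-2-yl]-2-(2-methylbut-3-en-2-yl)-1,2-dihydronaphthalene-1-carboxylic acid | CC(C)(C)[Si](c1ccccc1)(c1ccccc1)OC[C@@H](C)c1cc2c(c(OCc3ccccc3)c1OCc1ccccc1)[C@H](C(=O)O)[C@H](C(C)(C)C=C)C=C2
F7 | step 12 | (3,3-dimethylpent-4-en-1-yn-1-yl)(methyl)zinc | C=CC(C)(C)C#C[Zn]C
F8 | step 12 | ethyl 2-{2,3-bis(benzyloxy)-4-[(2S)-1-(tert-butyldiphenylsilyloxy)propan-2-yl]-6-[(1S)-1-hydroxy-4,4-dimethylhex-5-en-2-yn-1-yl]phenyl}pent-4-enoate (C10 epimers) | CCOC(=O)C(CC=C)c1c(OCc2ccccc2)c(OCc2ccccc2)c([C@H](C)CO[Si](c2ccccc2)(c2ccccc2)C(C)(C)C)cc1[C@@H](O)C#CC(C)(C)C=C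
F9 | step 12 | ethyl 2-{2,3-bis(benzyloxy)-4-[(2S)-1-(tert-butyldiphenylsilyloxy)propan-2-yl]-6-[(1S,2Z)-1-hydroxy-4,4-dimethyl-3-(triethoxysilyl)hexa-2,5-dien-1-yl]phenyl}pent-4-enoate (C10 epimers) | CCOC(=O)C(CC=C)c1c(OCc2ccccc2)c(OCc2ccccc2)c([C@H](C)CO[Si](c2ccccc2)(c2ccccc2)C(C)(C)C)cc1[C@@H](O)/C=C(\[Si](OCC)(OCC)OCC)C(C)(C)C=C
F10 | step 7 | ethyl 2-[2,3-bis(benzyloxy)-6-(dimethoxymethyl)-4-(3-hydroxyprop-1-en-2-yl)phenyl]acetate | CCOC(=O)Cc1c(OCc2ccccc2)c(OCc2ccccc2)c(C(=C)CO)cc1C(OC)OC
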